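Ring A, the terminal phloroglucinol, is not coupled as an aryl unit but grown from an open chain on the B1 oxygen. Its 1,3,5-triol pattern around A C1, the ether-bearing carbon flanked by the C2 and C6 hydroxyls, is that of a cyclised 3,5-dioxohexanoate. The key step closes the A C1–C2 bond by intramolecular ester acylation of the aryloxy-substituted C6 carbanion of methyl 6-aryloxy-3,5-dioxohexanoate 16 (aryl = protected B–C dimer). Enolisation then delivers ring A with its most hindered ether already in place. Rings D–J follow as three further copies of the same dimer bromide 10 and one pyrogallol bromide 5, by copper-catalysed etherification.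

Key step: step 11

Remark: rings are lettered A (phloroglucinol end) to J, each numbered from the carbon whose ether oxygen leads towards ring A (ring A from its ether carbon); Bn = benzyl, MOM = methoxymethyl; the target has no stereocentre; 16 is drawn as the triketo tautomer although it should be largely enolised.

Step 1
Reactants: 1 4-bromo-2,6-difluorobenzaldehyde
Product: 2 4-bromo-2,6-bis(benzyloxy)benzaldehyde
Conditions: BnOH, NaH, THF, 0 → 50 °C
Reagents that add atoms: benzyl alcohol, OCc1ccccc1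
Why: Twofold nucleophilic aromatic substitution, in which both fluorides lie ortho to the formyl group and should be displaced by benzyloxide far faster than the para bromide, a much poorer leaving group in addition–elimination.

Step 2
Reactants: 2 4-bromo-2,6-bis(benzyloxy)benzaldehyde
Product: 4 4-bromo-2,6-bis(benzyloxy)phenol, via aryl formate 3 (not isolated)
Conditions: mCPBA, NaHCO3, CH2Cl2, 0 °C → rt; then KOH, MeOH–H2O, rt
Reagents that add atoms: mCPBA, OOC(=O)c1cccc(Cl)c1
Why: Baeyer–Villiger oxidation of an electron-rich benzaldehyde (Dakin-type), in which the 2,6-dialkoxyaryl group migrates in preference to hydrogen to give formate 3, which is saponified in the same flask.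

Step 3
Reactants: 4 4-bromo-2,6-bis(benzyloxy)phenol
Product: 5 5-bromo-1,2,3-tris(benzyloxy)benzene
Conditions: BnBr, K2CO3, DMF, rt
Reagents that add atoms: benzyl bromide, BrCc1ccccc1
Why: Williamson ether synthesis of a phenoxide with a reactive benzylic bromide.

Step 4
Reactants: 5 5-bromo-1,2,3-tris(benzyloxy)benzene
Product: 6 6-bromo-2,3,4-tris(benzyloxy)benzaldehyde
Conditions: Cl2CHOMe, SnCl4, CH2Cl2, −20 → 0 °C; then H2O
Reagents that add atoms: dichloromethyl methyl ether, COC(Cl)Cl; water, O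
Why: Rieche formylation (Friedel–Crafts type), in which the two free ring positions are equivalent, each para to one benzyloxy group and ortho to another, so a single aldehyde should form, and the mild Lewis acid at low temperature should spare the benzyl ethers.

Step 5
Reactants: 4 4-bromo-2,6-bis(benzyloxy)phenol; 6 6-bromo-2,3,4-tris(benzyloxy)benzaldehyde
Product: 7 6-[4-bromo-2,6-bis(benzyloxy)phenoxy]-2,3,4-tris(benzyloxy)benzaldehyde (B–C dimer aldehyde)
Conditions: CuO (0.5 equiv), K2CO3, pyridine, 110 °C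
Reagents that add atoms: none
Why: Ullmann diaryl ether synthesis in its classical ligand-free form, in which only the bromide of 6 is activated by the chelating ortho formyl group, whereas the bromide of 4 sits para to a phenoxide oxygen and that of 7 on an electron-rich unactivated ring, so the coupling should stop at the dimer.

Step 6
Reactants: 7 B–C dimer aldehyde
Product: 9 6-[4-bromo-2,6-bis(benzyloxy)phenoxy]-2,3,4-tris(benzyloxy)phenol, via aryl formate 8 (not isolated)
Conditions: mCPBA, NaHCO3, CH2Cl2, 0 °C → rt; then KOH, MeOH–THF–H2O, rt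
Reagents that add atoms: mCPBA, OOC(=O)c1cccc(Cl)c1
Why: Baeyer–Villiger (Dakin-type) oxidation, favoured because the formyl-bearing ring carries ortho and para oxygen donors that promote aryl migration to formate 8, whose saponification should free the C2 phenol of ring C while bromide and benzyl ethers stay untouched.

Step 7
Reactants: 9 6-[4-bromo-2,6-bis(benzyloxy)phenoxy]-2,3,4-tris(benzyloxy)phenol
Product: 10 1-[4-bromo-2,6-bis(benzyloxy)phenoxy]-3,4,5-tris(benzyloxy)-2-(methoxymethoxy)benzene (dimer bromide)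
Conditions: NaH, THF–DMF, 0 °C; MOMCl, rt
Reagents that add atoms: chloromethyl methyl ether, COCCl
Why: Williamson-type O-alkylation with the small and highly reactive chloromethyl ether, which should tolerate the two ortho substituents of the phenoxide.

Step 8
Reactants: 10 dimer bromide
Product: 11 3,5-bis(benzyloxy)-4-[3,4,5-tris(benzyloxy)-2-(methoxymethoxy)phenoxy]phenol (B–C phenol)
Conditions: Pd2(dba)3, tBuXPhos, KOH, 1,4-dioxane–H2O, 100 °C; then aq. NaH2PO4
Reagents that add atoms: potassium hydroxide, [K+].[OH-]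
Why: Palladium-catalysed hydroxylation of an aryl bromide with hydroxide (C–O cross-coupling with a bulky biarylphosphine), whose basic conditions benzyl and MOM ethers should survive.

Step 9
Reactants: 11 B–C phenol; 12 2-bromo-N-methoxy-N-methylacetamide
Product: 13 2-{3,5-bis(benzyloxy)-4-[3,4,5-tris(benzyloxy)-2-(methoxymethoxy)phenoxy]phenoxy}-N-methoxy-N-methylacetamide
Conditions: K2CO3, acetone, 55 °C
Reagents that add atoms: none
Why: Williamson alkylation (SN2) of the unhindered B1 phenoxide with a primary α-bromo amide, which installs the future A C1 and its neighbouring carbonyl carbon as an N-methoxy-N-methylamide in one operation.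

Step 10
Reactants: 13 aryloxy N-methoxy-N-methylacetamide; 14 methyl acetoacetate
Product: 16 methyl 6-{3,5-bis(benzyloxy)-4-[3,4,5-tris(benzyloxy)-2-(methoxymethoxy)phenoxy]phenoxy}-3,5-dioxohexanoate, via methyl acetoacetate dianion 15 (not isolated)
Conditions: 14, NaH, THF, 0 °C; n-BuLi, 0 °C; then 13, −78 → 0 °C; aq. NH4Cl
Reagents that add atoms: none
Why: Acylation of the acetoacetate dianion at its terminal carbon by an N-methoxy-N-methylamide, whose chelated tetrahedral adduct should persist until work-up so that the diketo ester is never exposed to excess nucleophile.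

Step 11
Reactants: 16 methyl 6-aryloxy-3,5-dioxohexanoate
Product: 18 2-{3,5-bis(benzyloxy)-4-[3,4,5-tris(benzyloxy)-2-(methoxymethoxy)phenoxy]phenoxy}benzene-1,3,5-triol (A–B–C trimer; ring A free), via 2-aryloxycyclohexane-1,3,5-trione 17 (not isolated)
Conditions: LiN(iPr)2 (4.5 equiv), THF, −78 °C → rt; then AcOH, 0 °C
Reagents that add atoms: none
Why: Excess amide base should remove the C4, C2 and finally the C6 protons of 16, and the C6 carbanion, an enolate carbon further acidified by the aryloxy oxygen, adds to the ester carbonyl C1 and expels methoxide in an intramolecular Claisen (Dieckmann-type) condensation. The closest known reaction type is the biomimetic Claisen cyclisation of β-polycarbonyl ester polyanions to phloroglucinols. Ring A closes in a 6-(enolendo)-exo-trig mode to trione 17, whose irreversible enolisation to the aromatic triphenoxide drives the step. No stereocentre is formed. The step needs acylation through carbon C6 to outrun acylation through the C5 enolate oxygen, which would give a 4-hydroxy-2-pyranone. Under full polyanion formation the last-formed and least stabilised carbanion at C6 is the most nucleophilic site, the methyl ester cannot ionise to an acylketene, and only the carbocyclic path ends in an aromatic ring.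

Step 12
Reactants: 18 A–B–C trimer triol
Product: 20 A–B–C trimer, ring A as 2,4,6-tris(benzyloxy)phenyl, MOM ether on C2 of ring C, via ring A triacetate 19 (not isolated)
Conditions: Ac2O, pyridine, rt; evaporate; then BnCl, NaH, H2O (3 equiv), DMF, 0 °C → rt
Reagents that add atoms: benzyl chloride, ClCc1ccccc1
Why: Acetylation followed by deacetylative Williamson benzylation in the same flask, in which hydroxide formed slowly from NaH and water unmasks one phenoxide at a time beside benzyl chloride and so should suppress the C-benzylation typical of free phloroglucinol anions.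

Step 13
Reactants: 20 MOM-protected A–B–C trimer
Product: 21 A–B–C trimer phenol (free OH on C2 of ring C; all other oxygens benzylated)
Conditions: conc. HCl (cat.), MeOH–THF, 50 °C
Reagents that add atoms: none
Why: Acid-catalysed acetal cleavage by transacetalisation to methanol, selective because the MOM ether is the only acetal and benzyl and diaryl ethers are stable to methanolic HCl.

Step 14
Reactants: 21 A–B–C trimer phenol; 10 dimer bromide
Product: 22 A–E pentamer, MOM ether on C2 of ring E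
Conditions: CuI, picolinic acid, K3PO4, DMSO, 100 °C (argon)
Reagents that add atoms: none
Why: Ullmann-type copper-catalysed diaryl ether synthesis with picolinic acid as ligand, a system suited to di-ortho-substituted phenols and electron-rich aryl bromides, helped here by the absence of ortho substituents at the bromide of 10.

Step 15
Reactants: 22 MOM-protected A–E pentamer
Product: 23 A–E pentamer phenol (free OH on C2 of ring E)
Conditions: conc. HCl (cat.), MeOH–THF, 50 °C
Reagents that add atoms: none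
Why: Acid-catalysed acetal cleavage of the single MOM ether, as in step 13.

Step 16
Reactants: 23 A–E pentamer phenol; 10 dimer bromide
Product: 24 A–G heptamer, MOM ether on C2 of ring G
Conditions: CuI, picolinic acid, K3PO4, DMSO, 100 °C (argon)
Reagents that add atoms: none
Why: Ullmann-type copper-catalysed etherification of the same phenol and bromide classes as in step 14.

Step 17
Reactants: 24 MOM-protected A–G heptamer
Product: 25 A–G heptamer phenol (free OH on C2 of ring G)
Conditions: conc. HCl (cat.), MeOH–THF, 50 °C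
Reagents that add atoms: none
Why: Acid-catalysed acetal cleavage of the single MOM ether, as in step 13.

Step 18
Reactants: 25 A–G heptamer phenol; 10 dimer bromide
Product: 26 A–I nonamer, MOM ether on C2 of ring I
Conditions: CuI, picolinic acid, K3PO4, DMSO, 100 °C (argon)
Reagents that add atoms: none
Why: Ullmann-type copper-catalysed etherification, the third use of the coupling of step 14 on the same functional groups.

Step 19
Reactants: 26 MOM-protected A–I nonamer
Product: 27 A–I nonamer phenol (free OH on C2 of ring I)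
Conditions: conc. HCl (cat.), MeOH–THF, 50 °C
Reagents that add atoms: none
Why: Acid-catalysed acetal cleavage of the single MOM ether, as in step 13.

Step 20
Reactants: 27 A–I nonamer phenol; 5 5-bromo-1,2,3-tris(benzyloxy)benzene
Product: 28 hexacosa-O-benzyl decamer A–J (all 26 hydroxyls of the target as benzyl ethers)
Conditions: CuI, picolinic acid, K3PO4, DMSO, 100 °C (argon)
Reagents that add atoms: none
Why: Ullmann-type copper-catalysed etherification with a small aryl bromide free of ortho substituents, which attaches ring J with its three oxygens already in place.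

Step 21
Reactants: 28 hexacosa-O-benzyl decamer
Product: 29 CNP0255890.0 (target)
Conditions: H2 (3 bar), Pd(OH)2/C, THF–MeOH, rt (argon work-up)
Reagents that add atoms: none
Why: Catalytic hydrogenolysis of all 26 benzyl ethers, under which diaryl ethers and the aromatic rings are inert, so the free polyphenol should be released without a further step.

Compound list
1 | 4-bromo-2,6-difluorobenzaldehyde | O=Cc1c(F)cc(Br)cc1F | starting material
2 | 4-bromo-2,6-bis(benzyloxy)benzaldehyde | O=Cc1c(OCc9ccccc9)cc(Br)cc1OCc9ccccc9 | intermediate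
3 | 4-bromo-2,6-bis(benzyloxy)phenyl formate (formed in the flask) | O=COc1c(OCc9ccccc9)cc(Br)cc1OCc9ccccc9 | intermediate
4 | 4-bromo-2,6-bis(benzyloxy)phenol | Oc1c(OCc9ccccc9)cc(Br)cc1OCc9ccccc9 | intermediate
5 | 5-bromo-1,2,3-tris(benzyloxy)benzene | Brc1cc(OCc9ccccc9)c(OCc9ccccc9)c(OCc9ccccc9)c1 | intermediate
6 | 6-bromo-2,3,4-tris(benzyloxy)benzaldehyde | O=Cc1c(Br)cc(OCc9ccccc9)c(OCc9ccccc9)c1OCc9ccccc9 | intermediate
7 | 6-[4-bromo-2,6-bis(benzyloxy)phenoxy]-2,3,4-tris(benzyloxy)benzaldehyde | Brc1cc(OCc9ccccc9)c(Oc2cc(OCc9ccccc9)c(OCc9ccccc9)c(OCc9ccccc9)c2C=O)c(OCc9ccccc9)c1 | intermediate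
8 | 6-[4-bromo-2,6-bis(benzyloxy)phenoxy]-2,3,4-tris(benzyloxy)phenyl formate (formed in the flask) | Brc1cc(OCc9ccccc9)c(Oc2cc(OCc9ccccc9)c(OCc9ccccc9)c(OCc9ccccc9)c2OC=O)c(OCc9ccccc9)c1 | intermediate
9 | 6-[4-bromo-2,6-bis(benzyloxy)phenoxy]-2,3,4-tris(benzyloxy)phenol | Brc1cc(OCc9ccccc9)c(Oc2cc(OCc9ccccc9)c(OCc9ccccc9)c(OCc9ccccc9)c2O)c(OCc9ccccc9)c1 | intermediate
10 | 1-[4-bromo-2,6-bis(benzyloxy)phenoxy]-3,4,5-tris(benzyloxy)-2-(methoxymethoxy)benzene (dimer bromide) | Brc1cc(OCc9ccccc9)c(Oc2cc(OCc9ccccc9)c(OCc9ccccc9)c(OCc9ccccc9)c2OCOC)c(OCc9ccccc9)c1 | intermediate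
11 | 3,5-bis(benzyloxy)-4-[3,4,5-tris(benzyloxy)-2-(methoxymethoxy)phenoxy]phenol (B–C phenol) | Oc1cc(OCc9ccccc9)c(Oc2cc(OCc9ccccc9)c(OCc9ccccc9)c(OCc9ccccc9)c2OCOC)c(OCc9ccccc9)c1 | intermediate
12 | 2-bromo-N-methoxy-N-methylacetamide | CON(C)C(=O)CBr | starting material
13 | 2-{3,5-bis(benzyloxy)-4-[3,4,5-tris(benzyloxy)-2-(methoxymethoxy)phenoxy]phenoxy}-N-methoxy-N-methylacetamide | CON(C)C(=O)COc1cc(OCc9ccccc9)c(Oc2cc(OCc9ccccc9)c(OCc9ccccc9)c(OCc9ccccc9)c2OCOC)c(OCc9ccccc9)c1 | intermediate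
14 | methyl acetoacetate | COC(=O)CC(C)=O | starting material
15 | methyl acetoacetate dianion, sodium lithium salt (formed in the flask) | COC(=O)[CH-]C(=O)[CH2-].[Na+].[Li+] | intermediate
16 | methyl 6-{3,5-bis(benzyloxy)-4-[3,4,5-tris(benzyloxy)-2-(methoxymethoxy)phenoxy]phenoxy}-3,5-dioxohexanoate | COC(=O)CC(=O)CC(=O)COc1cc(OCc9ccccc9)c(Oc2cc(OCc9ccccc9)c(OCc9ccccc9)c(OCc9ccccc9)c2OCOC)c(OCc9ccccc9)c1 | intermediate
17 | 2-aryloxycyclohexane-1,3,5-trione, aryl as in 16 (formed in the flask) | O=C1CC(=O)C(Oc2cc(OCc9ccccc9)c(Oc3cc(OCc9ccccc9)c(OCc9ccccc9)c(OCc9ccccc9)c3OCOC)c(OCc9ccccc9)c2)C(=O)C1 | intermediate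
18 | A–B–C trimer with free phloroglucinol ring A: 2-aryloxybenzene-1,3,5-triol, aryl as in 16 | Oc1cc(O)c(Oc2cc(OCc9ccccc9)c(Oc3cc(OCc9ccccc9)c(OCc9ccccc9)c(OCc9ccccc9)c3OCOC)c(OCc9ccccc9)c2)c(O)c1 | intermediate
19 | ring A triacetate of 18 (formed in the flask) | CC(=O)Oc1cc(OC(C)=O)c(Oc2cc(OCc9ccccc9)c(Oc3cc(OCc9ccccc9)c(OCc9ccccc9)c(OCc9ccccc9)c3OCOC)c(OCc9ccccc9)c2)c(OC(C)=O)c1 | intermediate
20 | A–B–C trimer, ring A tribenzyl ether, MOM ether on C2 of ring C | c1(OCc9ccccc9)cc(OCc9ccccc9)c(Oc2cc(OCc9ccccc9)c(Oc3cc(OCc9ccccc9)c(OCc9ccccc9)c(OCc9ccccc9)c3OCOC)c(OCc9ccccc9)c2)c(OCc9ccccc9)c1 | intermediate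
21 | A–B–C trimer phenol, free OH on C2 of ring C | c1(OCc9ccccc9)cc(OCc9ccccc9)c(Oc2cc(OCc9ccccc9)c(Oc3cc(OCc9ccccc9)c(OCc9ccccc9)c(OCc9ccccc9)c3O)c(OCc9ccccc9)c2)c(OCc9ccccc9)c1 | intermediate
22 | A–E pentamer, MOM ether on C2 of ring E | c1(OCc9ccccc9)cc(OCc9ccccc9)c(Oc2cc(OCc9ccccc9)c(Oc3cc(OCc9ccccc9)c(OCc9ccccc9)c(OCc9ccccc9)c3Oc3cc(OCc9ccccc9)c(Oc4cc(OCc9ccccc9)c(OCc9ccccc9)c(OCc9ccccc9)c4OCOC)c(OCc9ccccc9)c3)c(OCc9ccccc9)c2)c(OCc9ccccc9)c1 | intermediate
23 | A–E pentamer phenol, free OH on C2 of ring E | c1(OCc9ccccc9)cc(OCc9ccccc9)c(Oc2cc(OCc9ccccc9)c(Oc3cc(OCc9ccccc9)c(OCc9ccccc9)c(OCc9ccccc9)c3Oc3cc(OCc9ccccc9)c(Oc4cc(OCc9ccccc9)c(OCc9ccccc9)c(OCc9ccccc9)c4O)c(OCc9ccccc9)c3)c(OCc9ccccc9)c2)c(OCc9ccccc9)c1 | intermediate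
24 | A–G heptamer, MOM ether on C2 of ring G | c1(OCc9ccccc9)cc(OCc9ccccc9)c(Oc2cc(OCc9ccccc9)c(Oc3cc(OCc9ccccc9)c(OCc9ccccc9)c(OCc9ccccc9)c3Oc3cc(OCc9ccccc9)c(Oc4cc(OCc9ccccc9)c(OCc9ccccc9)c(OCc9ccccc9)c4Oc4cc(OCc9ccccc9)c(Oc5cc(OCc9ccccc9)c(OCc9ccccc9)c(OCc9ccccc9)c5OCOC)c(OCc9ccccc9)c4)c(OCc9ccccc9)c3)c(OCc9ccccc9)c2)c(OCc9ccccc9)c1 | intermediate
25 | A–G heptamer phenol, free OH on C2 of ring G | c1(OCc9ccccc9)cc(OCc9ccccc9)c(Oc2cc(OCc9ccccc9)c(Oc3cc(OCc9ccccc9)c(OCc9ccccc9)c(OCc9ccccc9)c3Oc3cc(OCc9ccccc9)c(Oc4cc(OCc9ccccc9)c(OCc9ccccc9)c(OCc9ccccc9)c4Oc4cc(OCc9ccccc9)c(Oc5cc(OCc9ccccc9)c(OCc9ccccc9)c(OCc9ccccc9)c5O)c(OCc9ccccc9)c4)c(OCc9ccccc9)c3)c(OCc9ccccc9)c2)c(OCc9ccccc9)c1 | intermediate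
26 | A–I nonamer, MOM ether on C2 of ring I | c1(OCc9ccccc9)cc(OCc9ccccc9)c(Oc2cc(OCc9ccccc9)c(Oc3cc(OCc9ccccc9)c(OCc9ccccc9)c(OCc9ccccc9)c3Oc3cc(OCc9ccccc9)c(Oc4cc(OCc9ccccc9)c(OCc9ccccc9)c(OCc9ccccc9)c4Oc4cc(OCc9ccccc9)c(Oc5cc(OCc9ccccc9)c(OCc9ccccc9)c(OCc9ccccc9)c5Oc5cc(OCc9ccccc9)c(Oc6cc(OCc9ccccc9)c(OCc9ccccc9)c(OCc9ccccc9)c6OCOC)c(OCc9ccccc9)c5)c(OCc9ccccc9)c4)c(OCc9ccccc9)c3)c(OCc9ccccc9)c2)c(OCc9ccccc9)c1 | intermediate
27 | A–I nonamer phenol, free OH on C2 of ring I | c1(OCc9ccccc9)cc(OCc9ccccc9)c(Oc2cc(OCc9ccccc9)c(Oc3cc(OCc9ccccc9)c(OCc9ccccc9)c(OCc9ccccc9)c3Oc3cc(OCc9ccccc9)c(Oc4cc(OCc9ccccc9)c(OCc9ccccc9)c(OCc9ccccc9)c4Oc4cc(OCc9ccccc9)c(Oc5cc(OCc9ccccc9)c(OCc9ccccc9)c(OCc9ccccc9)c5Oc5cc(OCc9ccccc9)c(Oc6cc(OCc9ccccc9)c(OCc9ccccc9)c(OCc9ccccc9)c6O)c(OCc9ccccc9)c5)c(OCc9ccccc9)c4)c(OCc9ccccc9)c3)c(OCc9ccccc9)c2)c(OCc9ccccc9)c1 | intermediate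
28 | hexacosa-O-benzyl decamer A–J | c1(OCc9ccccc9)cc(OCc9ccccc9)c(Oc2cc(OCc9ccccc9)c(Oc3cc(OCc9ccccc9)c(OCc9ccccc9)c(OCc9ccccc9)c3Oc3cc(OCc9ccccc9)c(Oc4cc(OCc9ccccc9)c(OCc9ccccc9)c(OCc9ccccc9)c4Oc4cc(OCc9ccccc9)c(Oc5cc(OCc9ccccc9)c(OCc9ccccc9)c(OCc9ccccc9)c5Oc5cc(OCc9ccccc9)c(Oc6cc(OCc9ccccc9)c(OCc9ccccc9)c(OCc9ccccc9)c6Oc6cc(OCc9ccccc9)c(OCc9ccccc9)c(OCc9ccccc9)c6)c(OCc9ccccc9)c5)c(OCc9ccccc9)c4)c(OCc9ccccc9)c3)c(OCc9ccccc9)c2)c(OCc9ccccc9)c1 | intermediate
29 | CNP0255890.0 | Oc1cc(O)c(Oc2cc(O)c(Oc3cc(O)c(O)c(O)c3Oc3cc(O)c(Oc4cc(O)c(O)c(O)c4Oc4cc(O)c(Oc5cc(O)c(O)c(O)c5Oc5cc(O)c(Oc6cc(O)c(O)c(O)c6Oc6cc(O)c(O)c(O)c6)c(O)c5)c(O)c4)c(O)c3)c(O)c2)c(O)c1 | target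

Total step count: 21. Longest linear sequence: 21 steps (steps 1 to 21; bromides 5 and 10 used in steps 14, 16, 18 and 20 are drawn from this same line).

Steps most likely to fail

Step 11. The polyanion may fail to cyclise because the ester is deactivated as its enolate, or ring closure may run through the C5 enolate oxygen (lactonisation) instead of through C6. The fallback gives up growing ring A and attaches it as a preformed aryl unit. Commercial 2,4,6-trihydroxybenzaldehyde is perbenzylated (BnBr, K2CO3, DMF) to 2,4,6-tris(benzyloxy)benzaldehyde F1. Baeyer–Villiger oxidation (mCPBA) gives 2,4,6-tris(benzyloxy)phenyl formate F2, and saponification gives 2,4,6-tris(benzyloxy)phenol F3. Copper-catalysed etherification of F3 with the dimer bromide under the conditions of step 14 sets out from 10 and comes back to the route at 20, bypassing steps 8 to 12.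

Step 5. Chemoselectivity between the three aryl bromides present may erode, so that the product bromide is etherified further (oligomerisation), or the di-ortho-substituted phenoxide may couple sluggishly. The fallback replaces copper catalysis by metal-free displacement of a fluoride. Bromide 5 undergoes bromine–lithium exchange (n-BuLi, THF, −78 °C) to 3,4,5-tris(benzyloxy)phenyllithium F4, which is fluorinated with N-fluorobenzenesulfonimide to 5-fluoro-1,2,3-tris(benzyloxy)benzene F5. Rieche formylation as in step 4 gives 6-fluoro-2,3,4-tris(benzyloxy)benzaldehyde F6. Nucleophilic aromatic substitution of its fluoride, ortho to the formyl group, by phenol 4 (Cs2CO3, DMAc, 120 °C) cannot touch a carbon–bromine bond. This fallback sets out from 5 and comes back at 7.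

Step 18. With the largest partners, slow copper insertion into the electron-rich bromide may let protodebromination of 10 and oxidative degradation of the hindered phenoxide compete. The fallback uses oxidative boron-based etherification at room temperature in place of halide coupling at 100 °C. Bromide 10 is converted by bromine–lithium exchange (n-BuLi, THF, −78 °C) into the aryllithium of the dimer F7, trapped with B(OMe)3 as the dimethyl arylboronate F8 and hydrolysed (aq. NH4Cl) to the arylboronic acid of the dimer F9. Chan–Lam coupling of F9 with phenol 25 (Cu(OAc)2, pyridine, 4 Å molecular sieves, air, CH2Cl2, rt), a reaction type established for 2,6-disubstituted phenols, sets out from 10 and comes back at 26.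

Further compounds
F1 | step 11 | 2,4,6-tris(benzyloxy)benzaldehyde | O=Cc1c(OCc9ccccc9)cc(OCc9ccccc9)cc1OCc9ccccc9
F2 | step 11 | 2,4,6-tris(benzyloxy)phenyl formate | O=COc1c(OCc9ccccc9)cc(OCc9ccccc9)cc1OCc9ccccc9
F3 | step 11 | 2,4,6-tris(benzyloxy)phenol | Oc1c(OCc9ccccc9)cc(OCc9ccccc9)cc1OCc9ccccc9
F4 | step 5 | 3,4,5-tris(benzyloxy)phenyllithium | [Li]c1cc(OCc9ccccc9)c(OCc9ccccc9)c(OCc9ccccc9)c1
F5 | step 5 | 5-fluoro-1,2,3-tris(benzyloxy)benzene | Fc1cc(OCc9ccccc9)c(OCc9ccccc9)c(OCc9ccccc9)c1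
F6 | step 5 | 6-fluoro-2,3,4-tris(benzyloxy)benzaldehyde | O=Cc1c(F)cc(OCc9ccccc9)c(OCc9ccccc9)c1OCc9ccccc9
F7 | step 18 | aryllithium of the dimer (lithium in place of the bromine of 10) | [Li]c1cc(OCc9ccccc9)c(Oc2cc(OCc9ccccc9)c(OCc9ccccc9)c(OCc9ccccc9)c2OCOC)c(OCc9ccccc9)c1
F8 | step 18 | dimethyl arylboronate of the dimer | COB(OC)c1cc(OCc9ccccc9)c(Oc2cc(OCc9ccccc9)c(OCc9ccccc9)c(OCc9ccccc9)c2OCOC)c(OCc9ccccc9)c1
F9 | step 18 | arylboronic acid of the dimer (B(OH)2 in place of the bromine of 10) | OB(O)c1cc(OCc9ccccc9)c(Oc2cc(OCc9ccccc9)c(OCc9ccccc9)c(OCc9ccccc9)c2OCOC)c(OCc9ccccc9)c1
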